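Early in a run, before much has happened, substrate is the easiest thing to read, so I started there.

| setting | eta | epsilon | gamma | red | teal |
|---|---|---|---|---|---|
| substrate | 10 mM | 10 mM | 10 mM | 10 mM | 10 mM |
| partner | 8.5 mM | 14 mM | 24 mM | 10.0 mM | 20.0 mM |
| capture agent | 1 mM | 1 mM | 1 mM | 1.00 mM | 1.00 mM |
| remark | run made earlier | run made earlier | run made earlier |  |  |
| time |  |  |  | 4.0 h | 4.0 h |

| run | time / h | substrate / % | trapped intermediate / % | open intermediate / % | product / % |
|---|---|---|---|---|---|
| eta | 0.333 | 90.6 | 0.7 | 9.7 | 0.9 |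
| eta | 0.667 | 83.4 | 0.9 | 11.6 | 4.0 |
| eta | 1.00 | 79.2 | 2.8 | 13.8 | 6.8 |
| eta | 2.00 | 67.1 | 3.7 | 12.5 | 17.2 |
| eta | 4.00 | 57.0 | 6.1 | 8.4 | 28.7 |
| epsilon | 0.333 | 84.9 | 0.6 | 13.4 | 1.0 |
| epsilon | 1.00 | 66.5 | 3.0 | 20.9 | 8.3 |
| epsilon | 2.00 | 50.0 | 4.0 | 18.1 | 23.4 |
| epsilon | 3.00 | 41.0 | 10.0 | 14.0 | 35.1 |
| epsilon | 4.00 | 38.5 | 7.5 | 10.9 | 44.3 |
| gamma | 0.833 | 52.3 | 2.5 | 30.8 | 10.9 |
| gamma | 1.50 | 38.5 | 6.0 | 29.7 | 25.3 |
| gamma | 2.50 | 25.8 | 9.6 | 20.4 | 46.5 |
| gamma | 3.00 | 20.7 | 8.0 | 19.6 | 52.0 |
| gamma | 4.00 | 16.2 | 8.8 | 12.9 | 63.9 |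

(readings scatter by 1 percentage point)



* which of these there is most of at the end, counted by the substrate in it, red (trapped intermediate / product / open intermediate / substrate)
* which of these there is most of at the end, counted by the substrate in it, teal (trapped intermediate / product / open intermediate / substrate)
* the largest of these amounts at the end, in percent of the substrate charged, red
* the largest of these amounts at the end, in percent of the substrate charged, teal

At the first reading of eta, substrate had fallen by about 0.940 mM against 8.5 mM of partner charged, so for that early moment I took [partner] at its charge. By 4.00 h the fall in eta came to 4.30 mM, half of that charge, so [partner] could not be frozen over a whole run, and the figure below is a working number read at a stated time, not a rate constant. I then defined the pull: the natural log of substrate charged over substrate remaining, divided by starting [partner] and by the time. Early on, eta read 34.9 L mol⁻¹ h⁻¹ and epsilon 35.1 L mol⁻¹ h⁻¹. Over the whole 4.0 h, eta read 16.5 L mol⁻¹ h⁻¹, about half of its early value, and epsilon read 17.0 L mol⁻¹ h⁻¹. Gamma read 19.0 L mol⁻¹ h⁻¹, higher than eta. So the pull at 4.0 h fell with time but changed little from flask to flask.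

Red looks nearly the same as eta, with 1.50 mM more partner. Holding the pull of eta, I reckoned red's substrate at 51.6%, against 57.0% in eta. Holding the pull of gamma, I reckoned teal's substrate at 21.9%. With gamma's intermediates, that left teal's product near 56.4%.

The forecast said substrate at 51.5% in red and product at 57% in teal, noting that “Both curves flatten as partner rises”. It used the same readings as I did, so our closeness is no check. Still, a pull that moved little from flask to flask and two flasks inside the charged range of partner gave good grounds to trust its interpolation.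

The flasks gave substrate at 49.6% in red and product at 56.6% in teal.

    substrate + partner ⇌ open intermediate (K = 350 L mol⁻¹, k = 39.0 L mol⁻¹ h⁻¹)
    open intermediate → product (k = 0.690 h⁻¹)
    open intermediate + capture agent → trapped intermediate (k = 260 L mol⁻¹ h⁻¹)
    partner → decomposed reagent (k = 0.120 h⁻¹)

Red's own pull came to 17.6 L mol⁻¹ h⁻¹, close to eta's, and teal's to 18.9 L mol⁻¹ h⁻¹, close to gamma's. Teal's substrate ended lower than red's, and the main reason is the difference in [partner]: teal's substrate stands at 22.1% with that difference and at 49.6% without it. Red with 2.5 mM of substrate has the same partner and time, so eta's pull again gives 51.6%. That flask computed 37.2%, a pull of 24.7 L mol⁻¹ h⁻¹, with 50.3% of its partner left against 25.2% in red.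

All runs were computed from invented constants.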